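**Retrosynthetic overview**

- The target is the 31-membered lactone of 30-hydroxytriacontanoic acid: ring oxygen, carbonyl C1 and methylenes C2–C30. Its only ring is opened at C25–C26, taken at the alkene oxidation level: target ⇐ C25=C26 ring alkene (hydrogenation) ⇐ acyclic diene ester hex-5-en-1-yl hexacos-25-enoate (ring-closing metathesis, loss of ethene).
- Enabling feature: C25–C26 sits in an unbranched methylene run, four CH2 (C27–C30) from the ring oxygen and 23 CH2 (C2–C24) from the carbonyl carbon. As C25=C26 it is the only reactive site of the ring, both carbons are unhindered monosubstituted alkene termini in the open precursor, and neither can chelate the ester carbonyl. One metathesis event therefore closes the whole ring.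
- Diene ester ⇐ hexacos-25-enoic acid + hex-5-en-1-ol (esterification). The C26 acid ⇐ 15-bromopentadecanoic acid + undec-10-enyl Grignard reagent (copper-catalysed sp3–sp3 coupling). Three commercial pieces: C11 + C15 + C6.
- Ring order: the single ring is formed in step 4 and saturated in step 5.

Key step: step 4

Remark: the target is read as C30H58O2 (one ester group, 29 ring methylenes, no stereocentre); carbon numbers follow the acid chain (C1 = carbonyl carbon, C30 = OCH2), and the ring alkene from step 4 is expected as an E/Z mixture that is carried on unseparated.

**Route**

Step 1
Reactants: 1 11-bromoundec-1-ene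
Product: 2 undec-10-en-1-ylmagnesium bromide (titrated THF solution, used directly)
Conditions: Mg turnings (1.3 equiv), I2 (cat.), THF, 40 °C, slow addition
Reagents that add atoms: magnesium, [Mg]
Why: Grignard reagent formation by insertion of magnesium metal into the primary C–Br bond is reliable for ω-alkenyl bromides, the remote terminal alkene being inert, and slow addition should keep Wurtz homocoupling low.

Step 2
Reactants: 3 15-bromopentadecanoic acid; 2 undec-10-en-1-ylmagnesium bromide
Product: 6 hexacos-25-enoic acid, via bromomagnesium 15-bromopentadecanoate 4 (not isolated), via bromomagnesium hexacos-25-enoate 5 (not isolated)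
Conditions: 2 (1.0 equiv), THF, −20 °C; then Li2CuCl4 (3 mol %), 2 (1.5 equiv), −20 to 0 °C; then 1 M HCl
Reagents that add atoms: none
Why: The first equivalent of 2 turns the acid into the unreactive magnesium carboxylate 4, after which a Kochi-type copper-catalysed sp3–sp3 cross-coupling of the Grignard reagent with the primary alkyl bromide should join C15 to C16 and give the C26 ω-alkenoic acid on acidification.

Step 3
Reactants: 6 hexacos-25-enoic acid; 7 hex-5-en-1-ol
Product: 8 hex-5-en-1-yl hexacos-25-enoate
Conditions: 7 (3 equiv), TsOH·H2O (5 mol %), toluene, reflux, Dean–Stark
Reagents that add atoms: none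
Why: Fischer esterification of an unhindered acid with a primary alcohol is driven to completion by azeotropic removal of water, and the two terminal alkenes should be inert to catalytic sulfonic acid.

Step 4
Reactants: 8 hex-5-en-1-yl hexacos-25-enoate
Product: 9 (E/Z)-oxacyclohentriacont-26-en-2-one
Conditions: second-generation Grubbs catalyst RuCl2(H2IMes)(PCy3)(=CHPh) (5 mol %), 1,4-benzoquinone (10 mol %), CH2Cl2, 40 °C, 1 mM, slow addition of 8, Ar sparge; then ethyl vinyl ether
Reagents that add atoms: none
Why: Ring-closing olefin metathesis by the Chauvin mechanism: the Ru benzylidene exchanges with one terminal alkene of 8 to give a Ru alkylidene, which adds to the other terminus through a ruthenacyclobutane and releases ethene, whose removal drives the reaction. The closest known reaction type is the RCM macrocyclization of ω-alkenyl ω-alkenoates to large-ring musk-type lactones. The single ring is closed head-to-tail as a 31-membered macrocycle in which both carbons of the new C25=C26 bond (ring positions 26 and 27) become ring members. No stereocentre is formed, and the alkene geometry is irrelevant because step 5 removes it. The step needs ring closure to win over intermolecular metathesis, which high dilution with slow addition and the reversibility that lets oligomers back-bite to the ring should secure. It also needs the double bonds to stay in place, which 1,4-benzoquinone as Ru-hydride scavenger and the unhindered, non-chelating position of both alkenes (four and 23 methylenes from the ester) should secure.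

Step 5
Reactants: 9 (E/Z)-oxacyclohentriacont-26-en-2-one
Product: 10 oxacyclohentriacontan-2-one (30-triacontanolide)
Conditions: H2 (1 atm), 10% Pd/C, EtOAc, rt
Reagents that add atoms: none
Why: Heterogeneous catalytic hydrogenation should saturate the disubstituted ring alkene of either geometry while the lactone stays untouched, so both isomers converge on the saturated macrolide.

**Compound list**

1 | 11-bromoundec-1-ene | C=CCCCCCCCCCBr | starting material
2 | undec-10-en-1-ylmagnesium bromide | C=CCCCCCCCCC[Mg]Br | intermediate
3 | 15-bromopentadecanoic acid | OC(=O)CCCCCCCCCCCCCCBr | starting material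
4 | bromomagnesium 15-bromopentadecanoate | Br[Mg]OC(=O)CCCCCCCCCCCCCCBr | intermediate
5 | bromomagnesium hexacos-25-enoate | Br[Mg]OC(=O)CCCCCCCCCCCCCCCCCCCCCCCC=C | intermediate
6 | hexacos-25-enoic acid | OC(=O)CCCCCCCCCCCCCCCCCCCCCCCC=C | intermediate
7 | hex-5-en-1-ol | OCCCCC=C | starting material
8 | hex-5-en-1-yl hexacos-25-enoate | C=CCCCCOC(=O)CCCCCCCCCCCCCCCCCCCCCCCC=C | intermediate
9 | (E/Z)-oxacyclohentriacont-26-en-2-one (E isomer drawn, mixture carried on) | O=C1CCCCCCCCCCCCCCCCCCCCCCC/C=C/CCCCO1 | intermediate
10 | oxacyclohentriacontan-2-one | O=C1CCCCCCCCCCCCCCCCCCCCCCCCCCCCCO1 | target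

**Summary**

Total step count: 5. Longest linear sequence: 5 steps (1 → 2 → 6 → 8 → 9 → 10).

Steps most likely to fail:

Step 4. At the dilution needed, intermolecular metathesis (linear oligomers, cyclic dimer) may outrun ring closure. Ru-hydride-mediated migration of the terminal double bonds before closure would also give ring-contracted homologues that become inseparable after hydrogenation. The fallback closes the ring at the ester C–O bond instead of at C25–C26. It sets out from 6 and 7. Cross-metathesis of 6 with excess 7 (second-generation Grubbs catalyst, CH2Cl2, 40 °C) should give (E/Z)-30-hydroxytriacont-25-enoic acid F1. Hydrogenation (H2, Pd/C, THF) should give 30-hydroxytriacontanoic acid F2. Activation with 2,4,6-trichlorobenzoyl chloride and Et3N in THF should give 30-hydroxytriacontanoic 2,4,6-trichlorobenzoic anhydride F3. Slow addition of F3 to DMAP in refluxing toluene at high dilution (Yamaguchi macrolactonization) comes back to the route at 10.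

Step 2. Precipitation of the magnesium carboxylate may slow the copper-catalysed cross-coupling so that homocoupling of 2 and halogen–magnesium exchange take over. The fallback masks the carboxyl group first as the ester the route needs anyway. It sets out from 3 and 7. Fischer esterification (TsOH, toluene, Dean–Stark) should give hex-5-en-1-yl 15-bromopentadecanoate F4. Homogeneous coupling of F4 with 2 (Li2CuCl4 cat., N-methylpyrrolidone as co-solvent, THF, 0 °C, where the ester is expected to be spared) rejoins the route at 8 and bypasses 6.

Step 3. Prolonged heating with acid may cause migration of the terminal double bonds or addition of the alcohol across them, which would spoil the ring size set in step 4. The fallback makes the ester by O-alkylation under basic conditions instead of acyl substitution under acid. It sets out from 6. Cs2CO3 in DMF should give caesium hexacos-25-enoate F5, which is alkylated with 6-bromohex-1-ene (BrCCCCC=C) at 50 °C in an SN2 reaction and comes back to the route at 8.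

**Further compounds**

F1 | step 4 | (E/Z)-30-hydroxytriacont-25-enoic acid (E isomer drawn) | OC(=O)CCCCCCCCCCCCCCCCCCCCCCC/C=C/CCCCO
F2 | step 4 | 30-hydroxytriacontanoic acid | OC(=O)CCCCCCCCCCCCCCCCCCCCCCCCCCCCCO
F3 | step 4 | 30-hydroxytriacontanoic 2,4,6-trichlorobenzoic anhydride | O=C(OC(=O)c1c(Cl)cc(Cl)cc1Cl)CCCCCCCCCCCCCCCCCCCCCCCCCCCCCO
F4 | step 2 | hex-5-en-1-yl 15-bromopentadecanoate | C=CCCCCOC(=O)CCCCCCCCCCCCCCBr
F5 | step 3 | caesium hexacos-25-enoate | [Cs+].[O-]C(=O)CCCCCCCCCCCCCCCCCCCCCCCC=C
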